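(The constants are invented; the rest is arithmetic.)

You are asked 4 things about one flask, and the last 2 turn on how far the two mirror-image substrates have parted by the point in question.

left-handed substrate 20 mM; coupling partner 3.00 equiv; free catalyst 0.5 mol%; impurity 81 µM; added ligand 60 µM; right-handed substrate 20 mM

    free catalyst + impurity → spent catalyst (k1 = 69000 M⁻¹ h⁻¹)
    free catalyst + right-handed substrate ⇌ catalyst intermediate B (K2 = 150 M⁻¹, k2 = 3.4 × 10⁵ M⁻¹ h⁻¹)
    free catalyst + left-handed substrate ⇌ catalyst intermediate A (K3 = 670 M⁻¹, k3 = 16000 M⁻¹ h⁻¹)
    free catalyst + added ligand ⇌ idle complex (K4 = 12000 M⁻¹, k4 = 9300 M⁻¹ h⁻¹)
    coupling partner + catalyst intermediate B → free catalyst + right-handed product (k5 = 330 M⁻¹ h⁻¹)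
    coupling partner + catalyst intermediate A → free catalyst + left-handed product (k6 = 860 M⁻¹ h⁻¹)

* the form that holds most of the catalyst when 50% of the left-handed substrate and right-handed substrate together are converted (free catalyst / spent catalyst / catalyst intermediate A / idle complex / catalyst intermediate B)
* its share of the catalyst then
* apparent order in coupling partner when 50% of the left-handed substrate and right-handed substrate together are converted (percent change of the rate of making left-handed product for one percent more coupling partner charged)
* factor on the rate of making left-handed product when 50% of the left-handed substrate and right-handed substrate together are converted if coupling partner is charged twice over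

Start with the catalyst. Its charge is 100 µM, more than the 81 µM of impurity. If the impurity reacts completely, spent catalyst holds a fraction 81.0% and 0.190 keeps working.

Next comes the partner. Half of both substrates together uses a fraction 0.333 of its charge, so 0.667 remains. Replace its falling curve by the mean, 0.833 of the charge, or 50.0 mM. At that level, intermediate A goes on to product with probability 0.643 and intermediate B with 0.00723. The mean selectivity factor, the left-handed substrate's rate constant of loss over the right-handed one's, is therefore 4.19.

Let l and r be the fractions of each substrate left. Then l is r raised to that factor, and l + r = 1 at the point asked. One correction from 0.7 gives r = 0.732 and l = 0.268.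



Now the working catalyst divides. With the partner at its level there, a fraction 0.590 of intermediate A couples. Per free catalyst this gives 1.47 of intermediate A, 2.20 of intermediate B and 0.720 of idle complex, a sum with free catalyst of 5.39. Free catalyst is then 3.53 µM, so the impurity lives 4.11 h. At the rate of that point, the conversion takes 71.3 h, far longer. The largest form is spent catalyst.

With l held fixed, the order is 0.856. That is the weak link, since a larger charge lowers the selectivity factor and more left-handed substrate then remains at half conversion. One percent more partner raises l by 0.397 percent. The reforged order is 1.14, and held across a doubling it gives a factor 2.21.

The forecast says spent catalyst at 81%, order 1.27 and factor 2, noting that “a 1% larger charge raises the remaining partner by 1.5%”. Its order stands above mine and its factor below.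

The flask gives spent catalyst at 81.0%, order 1.2 and factor 2.05. It reaches that point after 37.0 h, making left-handed product at 0.179 mM h⁻¹. Carry the selectivity factor on to 40.0 h in this flask, where 72% of the right-handed substrate remains. Raised to 4.19, that fraction gives 25.2% for the left-handed substrate, and the flask holds 24%.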